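## The problem

Arene numbering used throughout: C1 carries the CH2CH2CO2C18H37 chain, C2 a free OH, C3 the OMe, C4 a free OH, and C5 and C6 hydrogen. The target 13 has no stereocentre, so the whole difficulty is constitutional: a 1,2,3,4-tetrasubstituted benzene in which four different groups stand in one fixed order and only the middle one of three neighbouring oxygens is methylated. A route through a preformed pyrogallol must tell three adjacent hydroxyls apart, and a route that attaches the chain by electrophilic substitution relies on kinetic site selectivity in a ring activated at every free position. The C2 hydroxyl and the ester carbonyl are placed for closure of a six-membered lactone with expulsion of 1-octadecanol 2 under acid, base or heat, so the ester is best carried from the start and the C2 oxygen kept masked until a last mild operation. The electron-rich methoxyresorcinol nucleus is oxidized easily as its phenolate, the stearyl ester rules out hydrides, excess organometallics and hydroxide, and the C18 chain makes every intermediate waxy and involatile, so a short route with volatile or water-soluble by-products is wanted. The feature that makes the key step possible is that ring atoms C1–C2–C3–C4 carry, in this order, a carbon chain, O, OMe and O, which is the pattern of the γ-carbon, ketone carbon, α-carbon and ester carbon of a 2-methoxy-3-oxo ester, while the remaining ring atoms C5 and C6 are two adjacent CH groups, that is, an acetylene unit. The benzene ring can therefore be cut into a four-carbon bis(silyl enol ether) diene and a two-carbon acetylene equivalent, and because both dienophile carbons end as CH the union poses no regiochemical question.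

## Retrosynthesis

13 ⇒ 9 + 10. The ring bonds C1–C6 and C4–C5 are cut, which traces the arene to a Diels–Alder reaction of the 1-methoxy-1,3-bis(silyloxy)diene 9 with phenyl vinyl sulfoxide 10 as acetylene equivalent. The cycloadduct 11 should undergo thermal sulfoxide elimination to the diene ketal 12, and hydrolysis of 12 aromatizes it to 13. The neighbouring [4+2] cut, with the chain on the two-carbon partner, would need an activating group on C1 to steer the orientation and would have to join two fully substituted carbons. Benzannulations through a dienylketene would need an acetylene bearing two oxygens or would leave an extra oxygen at C5. The precursor 9 is an open chain without a ring, and its connectivity alone fixes the order chain, OH, OMe, OH. Asked of the forward reaction are cycloaddition to a weak dienophile, clean syn-elimination, and loss of the methoxy group, not of the ring-bound oxygen, at C4.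

9 ⇒ 7. Two O–Si bonds are cut, through the monosilyl enol ether 8: the diene 9 is the bis(silyl enol ether) of the α-methoxy-β-keto ester 7. Soft enolization with a silylating agent and a tertiary amine is preferred to a strong amide base, because 7 also holds an enolizable CH2 beside the stearyl ester and that ester is itself an electrophile. The precursor 7 is an ordinary open-chain keto diester. The step must stop short of silylating the stearyl ester and should give the 4Z diene.

7 ⇒ 3 + 4. The C2–C3 bond of 7, between the α-carbon and the ketone carbon, is cut in a crossed Claisen sense. This gives the glutaric half ester 3, activated as the acid chloride 5, and methyl methoxyacetate 4, used as its lithium enolate 6. Building block 4 brings the C3 oxygen already methylated and the C4 oxygen as an ester carbonyl, so the three oxygens are differentiated by the choice of building block and not by a selective reaction. The neighbouring option, adding the methoxy group later by carbenoid O–H insertion, costs more steps and is kept as a fallback. The forward reaction must acylate the enolate at carbon and leave the stearyl ester alone.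

3 ⇒ 1 + 2. The ester C–O bond is cut: opening glutaric anhydride 1 with 1-octadecanol 2 desymmetrizes the diacid in one operation. Against esterification at the end, this installs the stearyl ester first, so no esterification is ever needed beside a free phenol. Both precursors are bulk chemicals, and the forward reaction only has to stop at the half ester.

## Roads not taken

Alternative 1: side-chain construction on a bought arene, the most obvious road. The cut is the Cα–Cβ bond of the chain. The forward key step is a Wittig olefination of 2,4-dihydroxy-3-methoxybenzaldehyde A1 with octadecyl (triphenylphosphoranylidene)acetate A2 to the cinnamate A3, followed by hydrogenation of A3. In this plan the 1,2,3,4-pattern with its differentiated middle oxygen is bought in A1, not solved, and any preparation of A1 returns to kinetic selectivity on a polyhydroxybenzene. The ylide A2 is basic enough to deprotonate the 4-hydroxybenzaldehyde unit of A1, which slows olefination, and the Z-isomer of A3 lactonizes to the coumarin A4 with loss of 2. With A2 made from 2 the sequence is no shorter than the chosen plan, in which the pattern follows from the connectivity of 7, made in one Claisen condensation from bulk building blocks.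

Alternative 2: aryne difunctionalization. The cut is at the C1–C bond to the chain and the C2–O bond. In the forward key step the aryne 4-(benzyloxy)-3-methoxy-1,2-didehydrobenzene A5 takes up an oxygen nucleophile and a carbon electrophile across the triple bond in an insertion and annulation sequence that closes a coumarin. The methoxy group beside the triple bond directs the nucleophilic atom, here oxygen, to the distal aryne carbon C1 and the carbon to C2. The product is therefore the 5,6-dioxygenated coumarin A6 and not the 7,8-pattern, whereas the target needs oxygen next to OMe. Even with the right orientation, the preparation of A5, alkene reduction, lactone alcoholysis and debenzylation would add at least four steps to the chosen plan.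

Alternative 3: cyclobutenone ring expansion from squaric acid. The cut is at the C1–C2 and C5–C6 bonds. In the forward key step dimethyl squarate A7 takes up the alkenyllithium (E)-[5-(tert-butyldimethylsilyloxy)pent-1-en-1-yl]lithium A8 to give the 4-alkenyl-4-hydroxycyclobutenone A9, and thermal Moore rearrangement of A9 gives the hydroquinone A10. The three neighbouring oxygens do come from A7, but A10 carries a fourth oxygen at C5 that must be removed, and its C3 and C4 oxygens are both methyl ethers that must then be told apart. The organolithium step excludes the ester, so the chain must travel masked as the silyl ether of A8 and be oxidized and esterified afterwards; the chosen plan needs none of these corrections.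

Key step: step 4

Remark on the chemistry: compounds 7, 10, 11 and 12 are used or formed as racemates or stereoisomer mixtures; all their stereocentres vanish in the arene.

## Steps

Step 1
Reactants: 1 glutaric anhydride; 2 1-octadecanol
Product: 3 5-(octadecyloxy)-5-oxopentanoic acid
Conditions: 4-(dimethylamino)pyridine (cat.), toluene, 90 °C
Reagents that add atoms: none
Why: Alcoholysis of a cyclic anhydride stops at the half ester because the carboxylic acid that is liberated does not acylate a second alcohol under these conditions; the stearyl ester is thus in place before any phenol exists.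

Step 2
Reactants: 3 5-(octadecyloxy)-5-oxopentanoic acid; 4 methyl methoxyacetate
Product: 7 1-methyl 7-octadecyl 2-methoxy-3-oxoheptanedioate, via acid chloride 5 (not isolated), via lithium ester enolate 6 (not isolated)
Conditions: 3, (COCl)2, HCONMe2 (cat.), CH2Cl2, 20 °C, evaporate; separately 4 (2.1 equiv), LiN(iPr)2 (2.1 equiv), THF, −78 °C; add 5, −78 °C; then 1 M HCl
Reagents that add atoms: none
Why: Crossed Claisen condensation (C-acylation of a lithium ester enolate by an acid chloride); at −78 °C the acid chloride should outcompete the stearyl ester as electrophile, and the second equivalent of 6 deprotonates the more acidic product and shields it from further acylation. The stereocentre at C2 of 7 forms racemic and is erased by enolization in step 3.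

Step 3
Reactants: 7 1-methyl 7-octadecyl 2-methoxy-3-oxoheptanedioate
Product: 9 octadecyl (4Z)-6,7-dimethoxy-5,7-bis(trimethylsilyloxy)hepta-4,6-dienoate, via monosilyl enol ether 8 (not isolated)
Conditions: Me3SiOSO2CF3 (2.3 equiv), Et3N (3 equiv), Et2O, 0 to 20 °C; decant from the ammonium salt, concentrate, use crude
Reagents that add atoms: trimethylsilyl trifluoromethanesulfonate, C[Si](C)(C)OS(=O)(=O)C(F)(F)F
Why: Soft enolization with a silyl triflate and a tertiary amine is the known route from β-keto esters to 1,3-bis(silyloxy)-1,3-dienes; the hydrogen between the carbonyls is silylated first to give 8, then the vinylogous γ-hydrogen, both more readily than the isolated stearyl ester. The 4Z geometry, with the chain cis to the C5 silyloxy group, is expected because it avoids the clash of the chain with the C6 methoxy group.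

Step 4
Reactants: 9 octadecyl (4Z)-6,7-dimethoxy-5,7-bis(trimethylsilyloxy)hepta-4,6-dienoate; 10 phenyl vinyl sulfoxide
Product: 13 octadecyl 3-(2,4-dihydroxy-3-methoxyphenyl)propanoate, via sulfinylcyclohexene cycloadduct 11 (not isolated), via cyclohexa-2,5-diene ketal 12 (not isolated)
Conditions: 10 (2 equiv), toluene, 100–110 °C, sealed tube, argon; then 0.5 M HCl, THF, 0 °C
Reagents that add atoms: none
Why: A normal-electron-demand Diels–Alder reaction between the tetraoxygenated diene 9 (4Z, so the chain points outward in the s-cis form) and the vinyl sulfoxide 10, a known acetylene equivalent, closes the six-membered carbocycle intermolecularly by forming C1–C6 and C4–C5 (arene numbering) to give 11. The closest known reaction types are the benzannulation of 1-alkoxy-1,3-bis(silyloxy)-1,3-dienes with alkynes to resorcinol derivatives and the Diels–Alder and sulfoxide-elimination sequence of aryl vinyl sulfoxides. At the same temperature 11 should lose benzenesulfenic acid by thermal syn-elimination; only C6 offers hydrogen beside the sulfinyl carbon because C4 is a fully substituted ketal carbon, so 12 forms as one alkene isomer. Cold dilute acid then cleaves the mixed methyl trimethylsilyl ketal at C4 to the ketone with loss of methanol, the cross-conjugated dienone tautomerizes to the phenol, and the C2 silyl ether is hydrolysed, so both flanking oxygens appear as free hydroxyls and the C3 methoxy group is untouched. No stereocentre survives: those of 11 (C1, C4, C5 and sulfur) are uncontrolled and all are destroyed on aromatization. No regiocontrol is needed, since C5 and C6 both end as CH: the orientation drawn in 11, which joins the nucleophilic chain-bearing diene terminus to the CH2 of 10, is the expected one, but the other orientation leads to 13 as well. The step does need retention of the C4 oxygen and survival of the open ester: the first is secured because ionization or desilylation of the O-silyl O-methyl ketal expels methanol and leaves C=O, the second because the C2 oxygen stays silylated until the short cold work-up, so the lactone cannot form during heating.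

## Compound list

1 | glutaric anhydride | O=C1CCCC(=O)O1 | starting material
2 | 1-octadecanol | CCCCCCCCCCCCCCCCCCO | starting material
3 | 5-(octadecyloxy)-5-oxopentanoic acid | CCCCCCCCCCCCCCCCCCOC(=O)CCCC(=O)O | intermediate
4 | methyl methoxyacetate | COCC(=O)OC | starting material
5 | octadecyl 5-chloro-5-oxopentanoate | CCCCCCCCCCCCCCCCCCOC(=O)CCCC(=O)Cl | intermediate
6 | lithium 1,2-dimethoxyethenolate | [Li+].[O-]C(OC)=COC | intermediate
7 | 1-methyl 7-octadecyl 2-methoxy-3-oxoheptanedioate (racemic) | CCCCCCCCCCCCCCCCCCOC(=O)CCCC(=O)C(OC)C(=O)OC | intermediate
8 | 1-methyl 7-octadecyl 2-methoxy-3-(trimethylsilyloxy)hept-2-enedioate (alkene geometry not defined) | CCCCCCCCCCCCCCCCCCOC(=O)CCCC(O[Si](C)(C)C)=C(OC)C(=O)OC | intermediate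
9 | octadecyl (4Z)-6,7-dimethoxy-5,7-bis(trimethylsilyloxy)hepta-4,6-dienoate (geometry at C6=C7 not defined) | CCCCCCCCCCCCCCCCCCOC(=O)CC/C=C(\O[Si](C)(C)C)C(OC)=C(OC)O[Si](C)(C)C | intermediate
10 | phenyl vinyl sulfoxide (racemic) | C=CS(=O)c1ccccc1 | starting material
11 | octadecyl 3-[3,4-dimethoxy-5-(phenylsulfinyl)-2,4-bis(trimethylsilyloxy)cyclohex-2-en-1-yl]propanoate (stereoisomer mixture) | CCCCCCCCCCCCCCCCCCOC(=O)CCC1CC(S(=O)c2ccccc2)C(OC)(O[Si](C)(C)C)C(OC)=C1O[Si](C)(C)C | intermediate
12 | octadecyl 3-[3,4-dimethoxy-2,4-bis(trimethylsilyloxy)cyclohexa-2,5-dien-1-yl]propanoate (stereoisomer mixture) | CCCCCCCCCCCCCCCCCCOC(=O)CCC1C=CC(OC)(O[Si](C)(C)C)C(OC)=C1O[Si](C)(C)C | intermediate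
13 | octadecyl 3-(2,4-dihydroxy-3-methoxyphenyl)propanoate | CCCCCCCCCCCCCCCCCCOC(=O)CCc1ccc(O)c(OC)c1O | target

## Step count and risk

Total step count: 4. Longest linear sequence: 4 steps, 1 → 3 → 7 → 9 → 13.

Step 4, the key step. The most likely failure is that thermal decay of the diene by silyl migration or oligomerization outruns the cycloaddition, because an unactivated vinyl sulfoxide is a weak dienophile and one terminus of 9 is fully substituted. Further risks:
- sulfenylation of unreacted diene by the sulfenic acid that is released;
- ionization of the C4 ketal with loss of the silyloxy group in place of the methoxy group, which would leave a methyl on the C4 oxygen;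
- acid-catalysed lactonization with loss of octadecanol during work-up.

The fallback gives up ring construction; it sets out from 2 and returns at 13. Purchased 2-methoxybenzene-1,3-diol F1 has its positions 4 and 6 equivalent and doubly activated. Acid-catalysed condensation of F1 with acrylic acid (CH3SO3H cat., toluene, reflux), an aryl ester formation followed by intramolecular Friedel–Crafts hydroarylation, should give 7-hydroxy-8-methoxychroman-2-one F2. Acid-catalysed alcoholysis of F2 in an excess of molten 2 with a catalytic amount of 4-MeC6H4SO3H at 80 °C then gives 13.

Step 3. The most likely failure is that enolization stops at the monosilyl stage, or that silylation also occurs beside the stearyl ester. Formation of the 4E diene, which reaches the s-cis form poorly, and hydrolysis on handling are further risks.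

The fallback carries the carboxyl group through ring formation as a carboxylate, which cannot compete in enolization; it sets out from 1 and 4 and returns at 13.
- Opening of 1 with the enolate 6 should give 6,7-dimethoxy-5,7-dioxoheptanoic acid F3.
- The trianion of F3, made with 3.1 equiv of LiN(iPr)2 in THF at −78 °C, is silylated with Me3SiCl to trimethylsilyl (4Z)-6,7-dimethoxy-5,7-bis(trimethylsilyloxy)hepta-4,6-dienoate F4.
- Heating F4 with 10 as in step 4 should give the cycloadduct trimethylsilyl 3-[3,4-dimethoxy-5-(phenylsulfinyl)-2,4-bis(trimethylsilyloxy)cyclohex-2-en-1-yl]propanoate F5.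
- Sulfoxide elimination from F5 gives the diene ketal trimethylsilyl 3-[3,4-dimethoxy-2,4-bis(trimethylsilyloxy)cyclohexa-2,5-dien-1-yl]propanoate F6.
- Aqueous acid converts F6 into 3-(2,4-dihydroxy-3-methoxyphenyl)propanoic acid F7, and F7 closes to the lactone F2 on warming with acid.
- Alcoholysis of F2 with 2, as in the fallback of step 4, gives 13.

Step 2. The most likely failure is proton transfer from the acid chloride to the enolate with ketene formation, or O-acylation and double acylation. Self-condensation of the enolate if the temperature rises and Claisen attack on the stearyl ester are further risks.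

The fallback introduces the methoxy group by carbenoid O–H insertion and not with the enolate; it sets out from 3 and returns at 7.
- 3 is converted with carbonyldiimidazole into octadecyl 5-(imidazol-1-yl)-5-oxopentanoate F8.
- C-acylation by F8 of the magnesium enolate generated from KO2CCH2CO2Me, MgCl2 and Et3N, followed by decarboxylation, gives 1-methyl 7-octadecyl 3-oxoheptanedioate F9.
- Regitz diazo transfer to F9 with 4-acetamidobenzenesulfonyl azide and Et3N in MeCN gives 1-methyl 7-octadecyl 2-diazo-3-oxoheptanedioate F10.
- O–H insertion of the carbenoid from F10 into methanol, catalysed by Rh2(OAc)4, then gives 7.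

## Further compounds

F1 | step 4 | 2-methoxybenzene-1,3-diol | COc1c(O)cccc1O
F2 | step 4 | 7-hydroxy-8-methoxychroman-2-one | COc1c(O)ccc2CCC(=O)Oc12
F3 | step 3 | 6,7-dimethoxy-5,7-dioxoheptanoic acid (racemic) | COC(=O)C(OC)C(=O)CCCC(=O)O
F4 | step 3 | trimethylsilyl (4Z)-6,7-dimethoxy-5,7-bis(trimethylsilyloxy)hepta-4,6-dienoate | C[Si](C)(C)OC(=O)CC/C=C(\O[Si](C)(C)C)C(OC)=C(OC)O[Si](C)(C)C
F5 | step 3 | trimethylsilyl 3-[3,4-dimethoxy-5-(phenylsulfinyl)-2,4-bis(trimethylsilyloxy)cyclohex-2-en-1-yl]propanoate (stereoisomer mixture) | C[Si](C)(C)OC(=O)CCC1CC(S(=O)c2ccccc2)C(OC)(O[Si](C)(C)C)C(OC)=C1O[Si](C)(C)C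
F6 | step 3 | trimethylsilyl 3-[3,4-dimethoxy-2,4-bis(trimethylsilyloxy)cyclohexa-2,5-dien-1-yl]propanoate (stereoisomer mixture) | C[Si](C)(C)OC(=O)CCC1C=CC(OC)(O[Si](C)(C)C)C(OC)=C1O[Si](C)(C)C
F7 | step 3 | 3-(2,4-dihydroxy-3-methoxyphenyl)propanoic acid | COc1c(O)ccc(CCC(=O)O)c1O
F8 | step 2 | octadecyl 5-(imidazol-1-yl)-5-oxopentanoate | CCCCCCCCCCCCCCCCCCOC(=O)CCCC(=O)n1ccnc1
F9 | step 2 | 1-methyl 7-octadecyl 3-oxoheptanedioate | CCCCCCCCCCCCCCCCCCOC(=O)CCCC(=O)CC(=O)OC
F10 | step 2 | 1-methyl 7-octadecyl 2-diazo-3-oxoheptanedioate | CCCCCCCCCCCCCCCCCCOC(=O)CCCC(=O)C(=[N+]=[N-])C(=O)OC
A1 | alternative 1 | 2,4-dihydroxy-3-methoxybenzaldehyde | COc1c(O)ccc(C=O)c1O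
A2 | alternative 1 | octadecyl (triphenylphosphoranylidene)acetate | CCCCCCCCCCCCCCCCCCOC(=O)C=P(c1ccccc1)(c1ccccc1)c1ccccc1
A3 | alternative 1 | octadecyl (E)-3-(2,4-dihydroxy-3-methoxyphenyl)prop-2-enoate | CCCCCCCCCCCCCCCCCCOC(=O)/C=C/c1ccc(O)c(OC)c1O
A4 | alternative 1 | 7-hydroxy-8-methoxy-2H-chromen-2-one | COc1c(O)ccc2ccc(=O)oc12
A5 | alternative 2 | 4-(benzyloxy)-3-methoxy-1,2-didehydrobenzene | COC1=C(OCc2ccccc2)C=CC#C1
A6 | alternative 2 | 6-(benzyloxy)-5-methoxy-2H-chromen-2-one | COc1c(OCc2ccccc2)ccc2oc(=O)ccc12
A7 | alternative 3 | 3,4-dimethoxycyclobut-3-ene-1,2-dione (dimethyl squarate) | COC1=C(OC)C(=O)C1=O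
A8 | alternative 3 | (E)-[5-(tert-butyldimethylsilyloxy)pent-1-en-1-yl]lithium | [Li]/C=C/CCCO[Si](C)(C)C(C)(C)C
A9 | alternative 3 | 4-[(1E)-5-(tert-butyldimethylsilyloxy)pent-1-en-1-yl]-4-hydroxy-2,3-dimethoxycyclobut-2-en-1-one (racemic) | CC(C)(C)[Si](C)(C)OCCC/C=C/C1(O)C(OC)=C(OC)C1=O
A10 | alternative 3 | 5-[3-(tert-butyldimethylsilyloxy)propyl]-2,3-dimethoxybenzene-1,4-diol | CC(C)(C)[Si](C)(C)OCCCc1cc(O)c(OC)c(OC)c1O
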